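No rate constants were given, so I read a time-like constant off the readings.

all flasks: starting complex 0.073 M

| charge | incoming ligand | remark | time |
|---|---|---|---|
| eta | 0.095 M | run made earlier |  |
| zeta | 0.14 M | run made earlier |  |
| delta | 0.19 M | run made earlier |  |
| autumn | 0.0876 M |  | 4.0 d |
| dusk | 0.109 M |  | 4.0 d |
| summer | 0.182 M |  | 4.0 d |

- eta (time / d: complex with two exchanged / %, complex with three exchanged / %): 0.625: 13.6, 5.4; 1.04: 14.2, 5.8; 1.67: 13.4, 5.7; 2.50: 12.9, 5.1; 3.00: 11.7, 5.3
- zeta (time / d: complex with two exchanged / %, complex with three exchanged / %): 0.208: 13.2, 4.1; 0.417: 16.4, 5.9; 0.833: 14.3, 6.3; 1.67: 11.4, 5.2; 3.00: 9.4, 4.6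
- delta (time / d: complex with two exchanged / %, complex with three exchanged / %): 0.625: 14.7, 7.5; 1.04: 10.7, 4.8; 1.67: 6.7, 4.1; 2.50: 5.1, 2.2; 3.00: 3.6, 2.2

(readings scatter by 0.3 percentage points)

- in percentages every species weighs as the starting complex in it: one idle adduct or self-condensation product counts as two
- for complex with three exchanged the idle adduct is counted in
- the numbers in the tables scatter with a standard deviation of 0.3 percentage points
- reactions considered so far: complex with one exchanged + incoming ligand -> leaving ligand + complex with two exchanged; complex with two exchanged + incoming ligand -> leaving ligand + complex with three exchanged; complex with three exchanged + incoming ligand -> leaving ligand + complex with four exchanged; starting complex + complex with three exchanged <-> idle adduct; starting complex + incoming ligand -> leaving ligand + complex with one exchanged; 2 starting complex -> self-condensation product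
- in an amount of complex with three exchanged, one idle adduct counts as one complex with three exchanged

- final complex with two exchanged, as a percentage of the starting complex charged, for each flask in turn (autumn, dusk, summer)

1. I called λ the late loss constant: the natural logarithm of the ratio of complex with two exchanged at 1.67 d to that at 3.00 d, divided by the days between. I treated it as a pseudo-first-order constant, net of any supply of complex with two exchanged, and it carried the scatter of its two readings. The delta run read 0.467 /d, and the eta run read 0.102 /d.

2. Fast extreme: I let the loss run on at λ until 4.0 d. From the last readings, that gave 10.6 % for autumn, using eta, and 2.26 % for summer, using delta.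

3. Frozen extreme: I let the loss stop at the reading before the last. That gave eta's 12.9 % for autumn and delta's 5.1 % for summer.

4. Autumn was charged with less incoming ligand than eta, and summer with less than delta. So I expected each to fall no faster than its neighbour. I expected the incoming ligand to fade gradually, so I took the middle of each pair: 11.7 % for autumn and 3.68 % for summer. I reckoned no value for dusk.

5. The forecast gave 11.3 %, 10 % and 3 %, on the ground that “what matters is the ligand left over”. Its autumn value stood below mine, and so did its summer value.

The flasks gave 12.1 % for autumn, 11.6 % for dusk and 4.01 % for summer, so the forecast held within its margin.

    complex with one exchanged + incoming ligand → leaving ligand + complex with two exchanged (k = 0.0313 /M/min)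
    complex with two exchanged + incoming ligand → leaving ligand + complex with three exchanged (k = 0.0322 /M/min)
    complex with three exchanged + incoming ligand → leaving ligand + complex with four exchanged (k = 0.0791 /M/min)
    starting complex + complex with three exchanged ⇌ idle adduct, settled at all times (K = 9.17 /M)
    starting complex + incoming ligand → leaving ligand + complex with one exchanged (k = 0.0290 /M/min)
    2 starting complex → self-condensation product (k = 0.0388 /M/min)

Parking starting complex as idle adduct made no difference to complex with two exchanged in dusk. In autumn, incoming ligand stood at 0.43 % of its charge at 4.00 d. Between 2.00 d and 4.00 d, autumn's λ came to 0.0201 /d, smaller than eta's reading. Over the same interval, summer's λ came to 0.250 /d, smaller than delta's reading.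

The numbers in the tables were computed with made-up constants; scatter was added.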